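**Retrosynthetic overview**

1. Target 22 ⇐ tetrabenzyl ether 21 ⇐ 4-(phenylsulfanyl)flavan 20: after the key step only four O-benzyl groups and one temporary C4–S bond are removed.
2. Key disconnection: ring C (the pyran ring) of 20 is opened at C4–C4a and at C2–C3, giving the O-aryl O-pivaloyl acetal 18 and phenyl vinyl sulfide 19 as the C3–C4 unit (catalytic enantioselective oxa-Povarov reaction, a formal [4+2]).
3. Enabling feature: C2 carries O1 and the ring B aryl group, so it is an oxocarbenium carbon in disguise. O1 sits on ring A, whose C4a is ortho to O1 and para to the C7 oxygen, and C3–C4 is an unsubstituted ethano bridge, so C4a=C8a–O1=C2(+) is a cationic 2-oxadiene for a two-carbon partner.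
4. 18 ⇐ phenol 13 + aldehyde 15 + pivaloyl chloride. 13 ⇐ ketone 11 (C=O to CH2, O-deallylation) ⇐ chalcone 9 + boronic acid 10 (rhodium-catalysed asymmetric 1,4-arylation sets the diarylmethine centre) ⇐ aldehyde 5 + acetophenone 8.
5. Ring order: rings A and B and both side-chain arenes are bought; ring C is the only ring formed (step 10).

Key step: step 10

Assumption: compounds 1, 2, 4, 6, 7, 10, 14, 16 and 19 are taken as commercial, and the hand named for each of the rhodium and oxazaborolidine catalysts is the one expected from the accepted induction model to deliver the stated face; the antipode would be used if a test reaction showed the opposite sense. For the chiral acid of step 10, a test reaction settles the choice of hand.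

**Route**

Step 1
Reactants: 1 2,4-dihydroxybenzaldehyde; 2 allyl bromide
Product: 3 4-(allyloxy)-2-hydroxybenzaldehyde
Conditions: allyl bromide (1.05 equiv), CsHCO3, MeCN, 60 °C
Reagents that add atoms: allyl bromide 2, C=CCBr
Why: Williamson etherification; the 4-OH is the more acidic hydroxyl and is not held in the hydrogen bond to the aldehyde, so one equivalent of halide under a weak base should alkylate it selectively.

Step 2
Reactants: 3 4-(allyloxy)-2-hydroxybenzaldehyde; 4 benzyl bromide
Product: 5 4-(allyloxy)-2-(benzyloxy)benzaldehyde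
Conditions: BnBr, K2CO3, DMF, 60 °C
Reagents that add atoms: benzyl bromide 4, BrCc1ccccc1
Why: Williamson etherification of the remaining, chelated phenol under more forcing conditions.

Step 3
Reactants: 6 1-[4-(benzyloxy)-2-hydroxyphenyl]ethan-1-one; 7 iodomethane
Product: 8 1-[4-(benzyloxy)-2-methoxyphenyl]ethan-1-one
Conditions: MeI, K2CO3, acetone, reflux
Reagents that add atoms: iodomethane 7, CI
Why: Williamson O-methylation of the chelated phenol.

Step 4
Reactants: 5 4-(allyloxy)-2-(benzyloxy)benzaldehyde; 8 1-[4-(benzyloxy)-2-methoxyphenyl]ethan-1-one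
Product: 9 (2E)-3-[4-(allyloxy)-2-(benzyloxy)phenyl]-1-[4-(benzyloxy)-2-methoxyphenyl]prop-2-en-1-one
Conditions: KOH (aq), EtOH/THF, rt
Reagents that add atoms: none
Why: Claisen–Schmidt condensation of a methyl ketone with a non-enolisable aldehyde; dehydration of the aldol should give the conjugated E-enone.

Step 5
Reactants: 9 the E-chalcone; 10 4-(benzyloxy)phenylboronic acid
Product: 11 (3R)-3-[4-(allyloxy)-2-(benzyloxy)phenyl]-1-[4-(benzyloxy)-2-methoxyphenyl]-3-[4-(benzyloxy)phenyl]propan-1-one
Conditions: [Rh(OH)((S)-BINAP)]2 (3 mol % Rh), 10 (2.5 equiv), dioxane/H2O 10:1, 50 °C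
Reagents that add atoms: 4-(benzyloxy)phenylboronic acid 10, OB(O)c1ccc(OCc2ccccc2)cc1
Why: Hayashi–Miyaura asymmetric 1,4-addition; transmetalation gives an aryl–rhodium species whose BINAP ligand should direct carbometalation to the Si face of C3 of the E-enone, and hydrolysis of the oxa-π-allyl rhodium intermediate releases the ketone with the (R)-diarylmethine centre.

Step 6
Reactants: 11 the (3R)-ketone
Product: 12 4-(allyloxy)-2-(benzyloxy)-1-[(1R)-3-[4-(benzyloxy)-2-methoxyphenyl]-1-[4-(benzyloxy)phenyl]propyl]benzene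
Conditions: Et3SiH (3 equiv), CF3CO2H, CH2Cl2, 0 °C to rt
Reagents that add atoms: none
Why: Kursanov–Parnes ionic hydrogenation; the protonated aryl ketone and then the alkoxy-stabilised benzylic cation each take hydride from the silane, while the stereocentre lies two carbons from the reacting carbon and is not touched.

Step 7
Reactants: 12 the allyl ether
Product: 13 3-(benzyloxy)-4-[(1R)-3-[4-(benzyloxy)-2-methoxyphenyl]-1-[4-(benzyloxy)phenyl]propyl]phenol
Conditions: Pd(PPh3)4 (2 mol %), K2CO3, MeOH/THF, rt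
Reagents that add atoms: none
Why: Tsuji–Trost-type deallylation; zerovalent palladium ionises the aryl allyl ether to a π-allyl complex and the phenoxide, methanol takes up the allyl group, and the benzyl ethers should not react.

Step 8
Reactants: 14 5-hydroxy-2-methoxybenzaldehyde; 4 benzyl bromide
Product: 15 5-(benzyloxy)-2-methoxybenzaldehyde
Conditions: BnBr, K2CO3, DMF, rt
Reagents that add atoms: benzyl bromide 4, BrCc1ccccc1
Why: Williamson etherification of the only free phenol.

Step 9
Reactants: 15 5-(benzyloxy)-2-methoxybenzaldehyde; 16 pivaloyl chloride; 13 the phenol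
Product: 18 [5-(benzyloxy)-2-methoxyphenyl]{3-(benzyloxy)-4-[(1R)-3-[4-(benzyloxy)-2-methoxyphenyl]-1-[4-(benzyloxy)phenyl]propyl]phenoxy}methyl 2,2-dimethylpropanoate (both epimers at the acetal carbon), via α-chloro pivalate 17 (not isolated)
Conditions: 15, PivCl, ZnCl2 (5 mol %), CH2Cl2, 0 °C to rt; then added to 13, Cs2CO3, MeCN, 0 °C
Reagents that add atoms: pivaloyl chloride 16, CC(C)(C)C(Cl)=O
Why: Addition of the acyl chloride across the aldehyde C=O (1-chloroalkyl ester formation) followed by O-alkylation of the caesium phenoxide at the chlorine-bearing carbon, as in the making of pivaloyloxymethyl ethers; the hindered pivaloyl carbonyl should resist acyl transfer, and the new acetal centre is lost again in step 10.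

Step 10
Reactants: 18 the O-aryl O-pivaloyl acetal; 19 phenyl vinyl sulfide
Product: 20 (2S)-7-(benzyloxy)-2-[5-(benzyloxy)-2-methoxyphenyl]-6-[(1R)-3-[4-(benzyloxy)-2-methoxyphenyl]-1-[4-(benzyloxy)phenyl]propyl]-4-(phenylsulfanyl)-3,4-dihydro-2H-chromene (C4 epimer mixture, 2,4-cis expected to predominate)
Conditions: confined imidodiphosphorimidate (IDPi) Brønsted acid (5 mol %, enantiomer chosen for the (2S) product), 19 (3 equiv), CH2Cl2/toluene, −60 to −40 °C
Reagents that add atoms: phenyl vinyl sulfide 19, C=CSc1ccccc1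
Why: Proposed new method: the chiral acid protonates the pivalate carbonyl of 18 and pivalic acid leaves (a carboxylate is a far better leaving group than the aryloxide, so only the O-aryl oxocarbenium ion forms), giving the E-configured cation C4a=C8a–O1=C2(+) as a contact ion pair with the confined chiral anion; the CH2 terminus of 19 then attacks the Si face of C2 (C2–C3 bond), the sulfur-stabilised cation at C4 is trapped at once by C4a of ring A (C4–C4a bond), and loss of the proton restores the arene and the acid. The closest known reaction type is the SnCl4-promoted oxa-Povarov reaction (racemic formal inverse-electron-demand [4+2] of aryl oxocarbenium ions with alkenes); what is new is chiral-anion control of its first bond formation, reasoned from the ion-pair control that the same acid class exerts in Prins, oxa-Pictet–Spengler and Mukaiyama-type reactions of oxocarbenium ions. Ring C closes as a six-membered cation–arene (Friedel–Crafts) cyclisation, 6-exo-trig at the thionium carbon, which completes the formal [4+2]. C2 is set by the catalyst alone, since the (R)-diarylmethine centre is too remote to interfere, and C4 forms as an epimer mixture that step 11 erases. The step needs ionisation towards the aryl oxocarbenium ion (secured by the pivalate), Markovnikov attack of the alkene (secured by sulfur), and closure at C4a and not at C8 (C4a is para to the 7-benzyloxy group and unhindered, C8 lies between two oxygen substituents).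

Step 11
Reactants: 20 the 4-(phenylsulfanyl)flavan
Product: 21 (2S)-7-(benzyloxy)-2-[5-(benzyloxy)-2-methoxyphenyl]-6-[(1R)-3-[4-(benzyloxy)-2-methoxyphenyl]-1-[4-(benzyloxy)phenyl]propyl]-3,4-dihydro-2H-chromene
Conditions: Raney Ni (W-2, acetone-deactivated), THF/EtOH, rt
Reagents that add atoms: none
Why: Raney nickel desulfurisation; hydrogenolysis of the benzylic C4–S bond removes the temporary activating group and the undefined C4 centre, while the aryl benzyl ethers and the C2–O1 bond are expected to survive at room temperature without added hydrogen.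

Step 12
Reactants: 21 the tetrabenzyl ether
Product: 22 (2S)-2-(5-hydroxy-2-methoxyphenyl)-6-[(1R)-3-(4-hydroxy-2-methoxyphenyl)-1-(4-hydroxyphenyl)propyl]-3,4-dihydro-2H-chromen-7-ol (CNP0239474.1)
Conditions: H2 (1 atm), Pd/C (10 %), EtOAc/MeOH, rt
Reagents that add atoms: none
Why: Catalytic hydrogenolysis of the four aryl benzyl ethers; the cyclic benzylic C2–O1 ether of a flavan should be cleaved far more slowly under neutral conditions at 1 atm, so both stereocentres are kept.

**Compound list**

1 | 2,4-dihydroxybenzaldehyde | O=Cc1ccc(O)cc1O | starting material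
2 | allyl bromide (3-bromoprop-1-ene) | C=CCBr | starting material
3 | 4-(allyloxy)-2-hydroxybenzaldehyde | O=Cc1ccc(OCC=C)cc1O | intermediate
4 | benzyl bromide | BrCc1ccccc1 | starting material
5 | 4-(allyloxy)-2-(benzyloxy)benzaldehyde | O=Cc1ccc(OCC=C)cc1OCc1ccccc1 | intermediate
6 | 1-[4-(benzyloxy)-2-hydroxyphenyl]ethan-1-one | CC(=O)c1ccc(OCc2ccccc2)cc1O | starting material
7 | iodomethane | CI | starting material
8 | 1-[4-(benzyloxy)-2-methoxyphenyl]ethan-1-one | CC(=O)c1ccc(OCc2ccccc2)cc1OC | intermediate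
9 | (2E)-3-[4-(allyloxy)-2-(benzyloxy)phenyl]-1-[4-(benzyloxy)-2-methoxyphenyl]prop-2-en-1-one | COc1cc(OCc2ccccc2)ccc1C(=O)/C=C/c1ccc(OCC=C)cc1OCc1ccccc1 | intermediate
10 | 4-(benzyloxy)phenylboronic acid | OB(O)c1ccc(OCc2ccccc2)cc1 | starting material
11 | (3R)-3-[4-(allyloxy)-2-(benzyloxy)phenyl]-1-[4-(benzyloxy)-2-methoxyphenyl]-3-[4-(benzyloxy)phenyl]propan-1-one | COc1cc(OCc2ccccc2)ccc1C(=O)C[C@H](c1ccc(OCc2ccccc2)cc1)c1ccc(OCC=C)cc1OCc1ccccc1 | intermediate
12 | 4-(allyloxy)-2-(benzyloxy)-1-[(1R)-3-[4-(benzyloxy)-2-methoxyphenyl]-1-[4-(benzyloxy)phenyl]propyl]benzene | COc1cc(OCc2ccccc2)ccc1CC[C@H](c1ccc(OCc2ccccc2)cc1)c1ccc(OCC=C)cc1OCc1ccccc1 | intermediate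
13 | 3-(benzyloxy)-4-[(1R)-3-[4-(benzyloxy)-2-methoxyphenyl]-1-[4-(benzyloxy)phenyl]propyl]phenol | COc1cc(OCc2ccccc2)ccc1CC[C@H](c1ccc(OCc2ccccc2)cc1)c1ccc(O)cc1OCc1ccccc1 | intermediate
14 | 5-hydroxy-2-methoxybenzaldehyde | COc1ccc(O)cc1C=O | starting material
15 | 5-(benzyloxy)-2-methoxybenzaldehyde | COc1ccc(OCc2ccccc2)cc1C=O | intermediate
16 | pivaloyl chloride | CC(C)(C)C(Cl)=O | starting material
17 | chloro[5-(benzyloxy)-2-methoxyphenyl]methyl 2,2-dimethylpropanoate (racemic) | COc1ccc(OCc2ccccc2)cc1C(Cl)OC(=O)C(C)(C)C | intermediate (not isolated)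
18 | [5-(benzyloxy)-2-methoxyphenyl]{3-(benzyloxy)-4-[(1R)-3-[4-(benzyloxy)-2-methoxyphenyl]-1-[4-(benzyloxy)phenyl]propyl]phenoxy}methyl 2,2-dimethylpropanoate (both epimers at the acetal carbon) | COc1cc(OCc2ccccc2)ccc1CC[C@H](c1ccc(OCc2ccccc2)cc1)c1ccc(OC(OC(=O)C(C)(C)C)c2cc(OCc3ccccc3)ccc2OC)cc1OCc1ccccc1 | intermediate
19 | phenyl vinyl sulfide | C=CSc1ccccc1 | starting material
20 | (2S)-7-(benzyloxy)-2-[5-(benzyloxy)-2-methoxyphenyl]-6-[(1R)-3-[4-(benzyloxy)-2-methoxyphenyl]-1-[4-(benzyloxy)phenyl]propyl]-4-(phenylsulfanyl)-3,4-dihydro-2H-chromene (C4 epimer mixture) | COc1cc(OCc2ccccc2)ccc1CC[C@H](c1ccc(OCc2ccccc2)cc1)c1cc2c(cc1OCc1ccccc1)O[C@H](c1cc(OCc3ccccc3)ccc1OC)CC2Sc1ccccc1 | intermediate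
21 | (2S)-7-(benzyloxy)-2-[5-(benzyloxy)-2-methoxyphenyl]-6-[(1R)-3-[4-(benzyloxy)-2-methoxyphenyl]-1-[4-(benzyloxy)phenyl]propyl]-3,4-dihydro-2H-chromene | COc1cc(OCc2ccccc2)ccc1CC[C@H](c1ccc(OCc2ccccc2)cc1)c1cc2c(cc1OCc1ccccc1)O[C@H](c1cc(OCc3ccccc3)ccc1OC)CC2 | intermediate
22 | (2S)-2-(5-hydroxy-2-methoxyphenyl)-6-[(1R)-3-(4-hydroxy-2-methoxyphenyl)-1-(4-hydroxyphenyl)propyl]-3,4-dihydro-2H-chromen-7-ol | COc1cc(O)ccc1CC[C@H](c1ccc(O)cc1)c1cc2c(cc1O)O[C@H](c1cc(O)ccc1OC)CC2 | target

**Step count and risks**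

Total step count: 12. Longest linear sequence: 10 steps (steps 1, 2, 4, 5, 6, 7, 9, 10, 11, 12).

Steps most likely to fail:

1. Step 10 (proposed new method). The chiral counter-anion may discriminate poorly between the faces of a large, flexible oxocarbenium ion. The vinyl sulfide may also be consumed by acid-induced self-condensation, and C2 may erode through reversible ionisation of the O1–C2 bond. The fallback closes ring C at O1–C2 by known chemistry; it sets out from 13 and 15 and comes back at 21, so steps 9, 10 and 11 are not needed. Phenol 13 is iodinated ortho to the hydroxyl and para to the benzyloxy group (NIS, cat. TsOH, MeCN, 0 °C) to give the iodophenol F1. Aldehyde 15 and vinylmagnesium bromide (THF, −78 °C) give the racemic allylic alcohol F2. A Heck reaction of F1 with F2 under ligand-free phase-transfer conditions (Pd(OAc)2, Bu4NCl, NaHCO3, DMF, 50 °C) ends with β-hydride elimination towards the carbinol and should give the 3-arylpropan-1-one F3. Corey–Bakshi–Shibata reduction with the (S)-methyl oxazaborolidine and BH3·SMe2 should give the (1R)-carbinol F4. An intramolecular Mitsunobu etherification (PPh3, DIAD, THF, 0 °C) then closes the pyran ring with inversion to give the (2S)-flavan 21.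

2. Step 9. The phenoxide may attack the pivaloyl carbonyl (acyl transfer) instead of the chlorine-bearing carbon, or the acetal may ionise or solvolyse during isolation. The fallback removes the acyl group from the design; it sets out from 15 and 13 and comes back at 20. Aldehyde 15 is converted into the dimethyl acetal F5 (HC(OMe)3, cat. TsOH, MeOH). F5 is turned into the α-chloro methyl ether F6 with acetyl chloride and catalytic ZnBr2 (CH2Cl2, 0 °C). F6 alkylates the sodium phenoxide of 13 (NaH, THF, 0 °C) to give the O-aryl O-methyl acetal F7. Under the conditions of step 10, with 5 Å molecular sieves to take up methanol, F7 should ionise to the same aryl oxocarbenium ion and give 20.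

3. Step 5. Carbometalation of the hindered, electron-rich enone may be slow against protodeboronation of the boronic acid, or the facial selectivity may be low. The fallback sets the centre by auxiliary control; it sets out from 5 and comes back at 11, so steps 3 and 4 are not needed. Aldehyde 5 undergoes Horner–Wadsworth–Emmons olefination with diethyl {2-oxo-2-[(4S)-2-oxo-4-phenyl-1,3-oxazolidin-3-yl]ethyl}phosphonate (LiCl, iPr2NEt, MeCN) to give the (E)-N-enoyl oxazolidinone F8. 4-(Benzyloxy)phenylmagnesium bromide with CuBr·SMe2 (THF, −40 °C) should add to the chelated s-cis imide anti to the 4-phenyl group (Si face of C3) to give the (3R)-adduct F9. MeNHOMe·HCl with AlMe3 (CH2Cl2, 0 °C) converts F9 into the Weinreb amide F10 and releases the auxiliary. The aryllithium from 4-(benzyloxy)-1-bromo-2-methoxybenzene and n-BuLi (THF, −78 °C) then gives ketone 11.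

**Further compounds**

F1 | step 10 | 5-(benzyloxy)-4-[(1R)-3-[4-(benzyloxy)-2-methoxyphenyl]-1-[4-(benzyloxy)phenyl]propyl]-2-iodophenol | COc1cc(OCc2ccccc2)ccc1CC[C@H](c1ccc(OCc2ccccc2)cc1)c1cc(I)c(O)cc1OCc1ccccc1
F2 | step 10 | 1-[5-(benzyloxy)-2-methoxyphenyl]prop-2-en-1-ol (racemic) | COc1ccc(OCc2ccccc2)cc1C(O)C=C
F3 | step 10 | 3-{4-(benzyloxy)-5-[(1R)-3-[4-(benzyloxy)-2-methoxyphenyl]-1-[4-(benzyloxy)phenyl]propyl]-2-hydroxyphenyl}-1-[5-(benzyloxy)-2-methoxyphenyl]propan-1-one | COc1cc(OCc2ccccc2)ccc1CC[C@H](c1ccc(OCc2ccccc2)cc1)c1cc(CCC(=O)c2cc(OCc3ccccc3)ccc2OC)c(O)cc1OCc1ccccc1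
F4 | step 10 | 5-(benzyloxy)-2-{(3R)-3-[5-(benzyloxy)-2-methoxyphenyl]-3-hydroxypropyl}-4-[(1R)-3-[4-(benzyloxy)-2-methoxyphenyl]-1-[4-(benzyloxy)phenyl]propyl]phenol | COc1cc(OCc2ccccc2)ccc1CC[C@H](c1ccc(OCc2ccccc2)cc1)c1cc(CC[C@@H](O)c2cc(OCc3ccccc3)ccc2OC)c(O)cc1OCc1ccccc1
F5 | step 9 | 4-(benzyloxy)-2-(dimethoxymethyl)-1-methoxybenzene | COc1ccc(OCc2ccccc2)cc1C(OC)OC
F6 | step 9 | 4-(benzyloxy)-2-[chloro(methoxy)methyl]-1-methoxybenzene (racemic, used in solution) | COc1ccc(OCc2ccccc2)cc1C(Cl)OC
F7 | step 9 | 2-(benzyloxy)-4-{[5-(benzyloxy)-2-methoxyphenyl](methoxy)methoxy}-1-[(1R)-3-[4-(benzyloxy)-2-methoxyphenyl]-1-[4-(benzyloxy)phenyl]propyl]benzene (both epimers at the acetal carbon) | COc1cc(OCc2ccccc2)ccc1CC[C@H](c1ccc(OCc2ccccc2)cc1)c1ccc(OC(OC)c2cc(OCc3ccccc3)ccc2OC)cc1OCc1ccccc1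
F8 | step 5 | (4S)-3-{(2E)-3-[4-(allyloxy)-2-(benzyloxy)phenyl]prop-2-enoyl}-4-phenyl-1,3-oxazolidin-2-one | C=CCOc1ccc(/C=C/C(=O)N2[C@@H](c3ccccc3)COC2=O)c(OCc2ccccc2)c1
F9 | step 5 | (4S)-3-{(3R)-3-[4-(allyloxy)-2-(benzyloxy)phenyl]-3-[4-(benzyloxy)phenyl]propanoyl}-4-phenyl-1,3-oxazolidin-2-one | O=C(C[C@H](c1ccc(OCc2ccccc2)cc1)c1ccc(OCC=C)cc1OCc1ccccc1)N1[C@@H](c2ccccc2)COC1=O
F10 | step 5 | (3R)-3-[4-(allyloxy)-2-(benzyloxy)phenyl]-3-[4-(benzyloxy)phenyl]-N-methoxy-N-methylpropanamide | CON(C)C(=O)C[C@H](c1ccc(OCc2ccccc2)cc1)c1ccc(OCC=C)cc1OCc1ccccc1
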